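**Plan**

- Retrosynthesis: the side chain is cut at C9′ (back to an N-acyl oxazolidinone), at C7′–C8′ (anti-aldol) and at the aryl O–CH2 bond (phenol alkylation). In the core, the O7–C6 and C8–C1 bonds of the tetrahydrofuran are cut together, releasing CH2=O and a cyclopropane-fused lactone, which goes back to an enal and bromomalonate.
- Enabling feature: in the 3,7-dioxabicyclo[3.3.0]octan-2-one, the tetrahydrofuran ring (C1, C5, C6, O7, C8) holds an O7–C8H2 unit between the benzylic carbon C6 (aryl donor) and C1 (α to the lactone C=O, acceptor). That ring is formaldehyde inserted into the C1–C6 bond of a donor–acceptor cyclopropane (C1–C5–C6) whose lactone ring (C1, C2, O3, C4, C5) is already fused on.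
- Forward order: cyclopropane (organocatalytic Michael-initiated ring closure), lactone ring (reduction/lactonisation), tetrahydrofuran ring by two-atom ring expansion of the cyclopropane, ester removal and phenol release, then the side chain by O-alkylation, anti-aldol and reductive auxiliary cleavage.
- Stereochemistry: C5 and C6 come from the (S)-diphenylprolinol silyl ether catalyst. C6 is then inverted stereospecifically in the ring expansion (exo aryl becomes endo, all-cis), and C1 follows from cis ring fusion. C7′ (R) and C8′ (S), erythro, come from the (S)-4-benzyloxazolidinone in the anti-aldol.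

Key step: step 4

Assumption: the MgCl2-catalysed anti-aldol of the (S)-4-benzyloxazolidinone imide is taken to follow the chelated Z-enolate model (aldehyde enters the enolate face anti to the benzyl group, as in alkylations of this auxiliary), giving the (2R,3R) adduct; if the sense proved opposite, the (R)-auxiliary would be used in the same way.

**Route**

Step 1
Reactants: 1 sinapaldehyde, (E)-3-(4-hydroxy-3,5-dimethoxyphenyl)prop-2-enal
Product: 2 (E)-3-[4-(benzyloxy)-3,5-dimethoxyphenyl]prop-2-enal
Conditions: BnBr, K2CO3, DMF, rt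
Reagents that add atoms: benzyl bromide, BrCc1ccccc1
Why: Williamson etherification; the acidic phenol is O-benzylated so that it cannot be alkylated by bromomalonate and the enal stays electrophilic for iminium catalysis.

Step 2
Reactants: 2; 3 dimethyl 2-bromomalonate
Product: 4 dimethyl (2R,3S)-2-formyl-3-[4-(benzyloxy)-3,5-dimethoxyphenyl]cyclopropane-1,1-dicarboxylate (aryl and formyl trans)
Conditions: (S)-α,α-diphenylprolinol trimethylsilyl ether (20 mol%), 2,6-lutidine (1.2 equiv), CH2Cl2, 0 °C to rt
Reagents that add atoms: none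
Why: Organocatalytic Michael-initiated ring closure: bromomalonate adds to the iminium ion of 2 on the Si face of the β-carbon (away from the diphenyl(silyloxy)methyl group of the catalyst) and the resulting enamine displaces bromide (3-exo-tet), which should set the aryl carbon S and the formyl carbon R.

Step 3
Reactants: 4
Product: 6 methyl (1S,5R,6S)-6-[4-(benzyloxy)-3,5-dimethoxyphenyl]-2-oxo-3-oxabicyclo[3.1.0]hexane-1-carboxylate (aryl exo), via hydroxymethyl diester 5 (not isolated)
Conditions: NaBH4, MeOH, 0 °C to rt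
Reagents that add atoms: none
Why: Chemoselective borohydride reduction of the aldehyde, after which the hydroxymethyl group lactonises onto the cis ester (intramolecular transesterification to the five-membered ring); no stereocentre is touched and the remaining ester on C1 serves as the second acceptor.

Step 4
Reactants: 6
Product: 7 methyl (1R,5R,6R)-6-[4-(benzyloxy)-3,5-dimethoxyphenyl]-2-oxo-3,7-dioxabicyclo[3.3.0]octane-1-carboxylate (aryl endo, cis to C4)
Conditions: (CH2O)n (5 equiv), Sn(OTf)2 (10 mol%), 4 Å MS, ClCH2CH2Cl, rt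
Reagents that add atoms: formaldehyde (from paraformaldehyde), C=O
Why: Sn(OTf)2 chelates the lactone and ester carbonyls on C1 and polarises the C1–C6 cyclopropane bond, so the formaldehyde oxygen opens the ring at the benzylic carbon C6 from the back side and the released malonate-type enolate at C1 closes onto the new O-methylene oxocarbenium carbon; one CH2=O unit is thereby inserted into C1–C6 and the three-membered ring grows by two atoms into the tetrahydrofuran. The closest known reaction is the Lewis acid-catalysed (3+2) annulation of aryl cyclopropane-1,1-dicarbonyl compounds with aldehydes, which runs with inversion at the donor carbon through an intimate ion pair. The tetrahydrofuran ring closes by C1–C8 bond formation (enolate carbon onto oxocarbenium carbon, formally 5-endo-trig, aldol-type, as is general for this annulation), and the lactone already present enforces cis ring fusion. C6 is set by SN2-type inversion, which turns the exo aryl of 6 into the endo aryl (6R) of the target; C5 is untouched and C1 is fixed by the ring fusion. The step needs stereospecific SN2 opening at C6, not ionisation to a free benzylic cation (which would leak to the exo epimer) and not attack at C5. The only moderately donating 4-benzyloxy-3,5-dimethoxyphenyl group (twisted 4-alkoxy, two meta methoxy groups), the benzylic polarisation of C1–C6 and the mild catalyst should secure this.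

Step 5
Reactants: 7
Product: 8 (1R,5R,6R)-6-[4-(benzyloxy)-3,5-dimethoxyphenyl]-3,7-dioxabicyclo[3.3.0]octan-2-one
Conditions: LiCl (3 equiv), H2O (2 equiv), DMSO, 130 °C
Reagents that add atoms: none
Why: Krapcho dealkoxycarbonylation: chloride demethylates the ester, the carboxylate loses CO2 through the lactone enolate, and protonation at C1 can only give the cis-fused bicycle (1R), while the neutral medium should leave the acid-labile endo aryl centre alone.

Step 6
Reactants: 8
Product: 9 (1R,5R,6R)-6-(4-hydroxy-3,5-dimethoxyphenyl)-3,7-dioxabicyclo[3.3.0]octan-2-one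
Conditions: H2 (1 atm), 10% Pd/C, EtOAc, rt, stopped at full conversion
Reagents that add atoms: none
Why: Hydrogenolysis of the aryl benzyl ether on palladium, which is expected to be faster than cleavage of the cyclic benzylic C6–O7 bond.

Step 7
Reactants: 10 (S)-4-benzyloxazolidin-2-one; 11 bromoacetyl bromide
Product: 12 (S)-4-benzyl-3-(2-bromoacetyl)oxazolidin-2-one
Conditions: n-BuLi, THF, −78 °C; then 11, −78 °C
Reagents that add atoms: none
Why: N-Acylation of the lithiated oxazolidinone by the acyl bromide, which reacts far faster than the alkyl bromide end at low temperature.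

Step 8
Reactants: 9; 12
Product: 13 (S)-4-benzyl-3-(2-{2,6-dimethoxy-4-[(1R,5R,6R)-2-oxo-3,7-dioxabicyclo[3.3.0]oct-6-yl]phenoxy}acetyl)oxazolidin-2-one
Conditions: K2CO3, NaI (cat.), acetone, rt
Reagents that add atoms: none
Why: Williamson-type SN2 O-alkylation of the hindered but acidic 2,6-dimethoxyphenol by the activated α-bromo imide, under mild carbonate conditions that should leave the lactone and the endo aryl centre untouched.

Step 9
Reactants: 13; 14 4-formyl-2-methoxyphenyl acetate (vanillin acetate)
Product: 15 (S)-4-benzyl-3-[(2R,3R)-3-(4-acetoxy-3-methoxyphenyl)-2-{2,6-dimethoxy-4-[(1R,5R,6R)-2-oxo-3,7-dioxabicyclo[3.3.0]oct-6-yl]phenoxy}-3-(trimethylsilyloxy)propanoyl]oxazolidin-2-one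
Conditions: MgCl2 (20 mol%), Et3N (2 equiv), Me3SiCl (1.5 equiv), EtOAc, rt; filtration through a short silica pad
Reagents that add atoms: chlorotrimethylsilane, C[Si](C)(C)Cl
Why: Magnesium halide-catalysed direct anti-aldol of an N-acyloxazolidinone (Evans anti-aldol): soft enolisation gives the chelated Z magnesium enolate, the aromatic aldehyde adds through a boat-like transition state on the face anti to the benzyl group to give the 2,3-anti (2R,3R) adduct, and silylation of the aldolate drives turnover and blocks retro-aldol.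

Step 10
Reactants: 15
Product: 17 (1R,5R,6R)-6-{4-[(1R,2S)-1,3-dihydroxy-1-(4-hydroxy-3-methoxyphenyl)propan-2-yl]oxy-3,5-dimethoxyphenyl}-3,7-dioxabicyclo[3.3.0]octan-2-one (the target), via silyl ether acetate diol 16 (not isolated)
Conditions: NaBH4 (4 equiv), THF/H2O (4:1), 0 °C; then MeOH, K2CO3 (cat.), 0 °C to rt; aq NH4Cl
Reagents that add atoms: none
Why: Borohydride should reduce the exocyclic imide carbonyl (activated by the α-aryloxy group and the oxazolidinone) to the primary alcohol in preference to the γ-lactone and release the auxiliary, and carbonate-catalysed methanolysis then removes the aryl acetate and the trimethylsilyl ether without touching any stereocentre.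

**Compound list**

1 | sinapaldehyde, (E)-3-(4-hydroxy-3,5-dimethoxyphenyl)prop-2-enal | COc1cc(/C=C/C=O)cc(OC)c1O | starting material
2 | (E)-3-[4-(benzyloxy)-3,5-dimethoxyphenyl]prop-2-enal | COc1cc(/C=C/C=O)cc(OC)c1OCc1ccccc1 | intermediate
3 | dimethyl 2-bromomalonate | COC(=O)C(Br)C(=O)OC | starting material
4 | dimethyl (2R,3S)-2-formyl-3-[4-(benzyloxy)-3,5-dimethoxyphenyl]cyclopropane-1,1-dicarboxylate | O=C[C@@H]1[C@@H](c2cc(OC)c(OCc3ccccc3)c(OC)c2)C1(C(=O)OC)C(=O)OC | intermediate
5 | dimethyl (2R,3S)-2-(hydroxymethyl)-3-[4-(benzyloxy)-3,5-dimethoxyphenyl]cyclopropane-1,1-dicarboxylate | OC[C@@H]1[C@@H](c2cc(OC)c(OCc3ccccc3)c(OC)c2)C1(C(=O)OC)C(=O)OC | intermediate (not isolated)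
6 | methyl (1S,5R,6S)-6-[4-(benzyloxy)-3,5-dimethoxyphenyl]-2-oxo-3-oxabicyclo[3.1.0]hexane-1-carboxylate | COC(=O)[C@@]12C(=O)OC[C@@H]1[C@H]2c1cc(OC)c(OCc2ccccc2)c(OC)c1 | intermediate
7 | methyl (1R,5R,6R)-6-[4-(benzyloxy)-3,5-dimethoxyphenyl]-2-oxo-3,7-dioxabicyclo[3.3.0]octane-1-carboxylate | COc1cc([C@@H]2OC[C@]3(C(=O)OC)C(=O)OC[C@@H]32)cc(OC)c1OCc1ccccc1 | intermediate
8 | (1R,5R,6R)-6-[4-(benzyloxy)-3,5-dimethoxyphenyl]-3,7-dioxabicyclo[3.3.0]octan-2-one | COc1cc([C@@H]2OC[C@@H]3C(=O)OC[C@@H]32)cc(OC)c1OCc1ccccc1 | intermediate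
9 | (1R,5R,6R)-6-(4-hydroxy-3,5-dimethoxyphenyl)-3,7-dioxabicyclo[3.3.0]octan-2-one | COc1cc([C@@H]2OC[C@@H]3C(=O)OC[C@@H]32)cc(OC)c1O | intermediate
10 | (S)-4-benzyloxazolidin-2-one | O=C1N[C@@H](Cc2ccccc2)CO1 | starting material
11 | bromoacetyl bromide | BrCC(Br)=O | starting material
12 | (S)-4-benzyl-3-(2-bromoacetyl)oxazolidin-2-one | O=C(CBr)N1C(=O)OC[C@@H]1Cc1ccccc1 | intermediate
13 | (S)-4-benzyl-3-(2-{2,6-dimethoxy-4-[(1R,5R,6R)-2-oxo-3,7-dioxabicyclo[3.3.0]oct-6-yl]phenoxy}acetyl)oxazolidin-2-one | COc1cc([C@@H]2OC[C@@H]3C(=O)OC[C@@H]32)cc(OC)c1OCC(=O)N1C(=O)OC[C@@H]1Cc1ccccc1 | intermediate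
14 | 4-formyl-2-methoxyphenyl acetate (vanillin acetate) | COc1cc(C=O)ccc1OC(C)=O | starting material
15 | (S)-4-benzyl-3-[(2R,3R)-3-(4-acetoxy-3-methoxyphenyl)-2-{2,6-dimethoxy-4-[(1R,5R,6R)-2-oxo-3,7-dioxabicyclo[3.3.0]oct-6-yl]phenoxy}-3-(trimethylsilyloxy)propanoyl]oxazolidin-2-one | COc1cc([C@@H](O[Si](C)(C)C)[C@H](C(=O)N2C(=O)OC[C@@H]2Cc2ccccc2)Oc2c(OC)cc([C@@H]3OC[C@@H]4C(=O)OC[C@@H]43)cc2OC)ccc1OC(C)=O | intermediate
16 | 4-[(1R,2S)-2-{2,6-dimethoxy-4-[(1R,5R,6R)-2-oxo-3,7-dioxabicyclo[3.3.0]oct-6-yl]phenoxy}-3-hydroxy-1-(trimethylsilyloxy)propyl]-2-methoxyphenyl acetate | COc1cc([C@@H](O[Si](C)(C)C)[C@H](CO)Oc2c(OC)cc([C@@H]3OC[C@@H]4C(=O)OC[C@@H]43)cc2OC)ccc1OC(C)=O | intermediate (not isolated)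
17 | (1R,5R,6R)-6-{4-[(1R,2S)-1,3-dihydroxy-1-(4-hydroxy-3-methoxyphenyl)propan-2-yl]oxy-3,5-dimethoxyphenyl}-3,7-dioxabicyclo[3.3.0]octan-2-one | COc1cc([C@@H](O)[C@H](CO)Oc2c(OC)cc([C@@H]3OC[C@@H]4C(=O)OC[C@@H]43)cc2OC)ccc1O | target

**Summary**

Total step count: 10. Longest linear sequence: 9 steps (steps 1 to 6, then 8 to 10; step 7 is a one-step side branch).

Steps most likely to fail:

1. Step 4 (ring expansion).
   - What may go wrong: ionisation of the C1–C6 bond to a free benzylic cation before C–O bond formation, so that stereospecificity is lost and the exo-aryl epimer forms; Friedel–Crafts hydroxymethylation of the electron-rich ring by activated formaldehyde; incorporation of formaldehyde oligomers.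
   - Fallback, setting out from 6 and coming back at 8: Cu(OTf)2-catalysed methanolysis (MeOH, CH2Cl2) opens the cyclopropane at C6 with inversion to the benzylic methyl ether, methyl (4R)-4-[(R)-(4-benzyloxy-3,5-dimethoxyphenyl)(methoxy)methyl]-2-oxooxolane-3-carboxylate F1. Krapcho dealkoxycarbonylation (LiCl, wet DMSO) gives (4R)-4-[(R)-(4-benzyloxy-3,5-dimethoxyphenyl)(methoxy)methyl]oxolan-2-one F2. Detrifluoroacetylative diazo transfer (LiN(SiMe3)2, CF3CO2CH2CF3; then MsN3, Et3N) goes through the 3-trifluoroacetyl lactone F3 to the 3-diazo lactone F4. Rh2(OAc)4-catalysed intramolecular carbene insertion into a C–H bond of the O-methyl group (1,5-insertion α to oxygen) then closes the tetrahydrofuran cis-fused, with the already inverted benzylic centre retained, to give 8.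

2. Step 9 (anti-aldol).
   - What may go wrong: erosion of anti/syn selectivity or a change of facial sense because the α-aryloxy group and its ortho methoxy groups alter magnesium chelation; sluggish or reversible addition.

3. Step 10 (reductive auxiliary cleavage).
   - What may go wrong: competing hydride attack on the γ-lactone (over-reduction to a diol) or retro-aldol fragmentation once the silyl ether is lost under the basic conditions.
   - Fallback, setting out from 15 and coming back at 17: LiOH/H2O2 (THF/H2O, 0 °C; Na2SO3 quench) cleaves the imide and, with the excess hydroxide, the aryl acetate and the silyl ether; the lactone opens reversibly and recloses on acidification to pH 3–4. This gives (2R,3R)-2-{2,6-dimethoxy-4-[(1R,5R,6R)-2-oxo-3,7-dioxabicyclo[3.3.0]oct-6-yl]phenoxy}-3-hydroxy-3-(4-hydroxy-3-methoxyphenyl)propanoic acid F5. BH3·THF (0 °C) then reduces the free carboxylic acid, which borane attacks much faster than a lactone, to the primary alcohol 17.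

Further compounds
F1 | step 4 | methyl (4R)-4-[(R)-(4-benzyloxy-3,5-dimethoxyphenyl)(methoxy)methyl]-2-oxooxolane-3-carboxylate (C3 epimers) | COC(=O)C1C(=O)OC[C@@H]1[C@@H](OC)c1cc(OC)c(OCc2ccccc2)c(OC)c1
F2 | step 4 | (4R)-4-[(R)-(4-benzyloxy-3,5-dimethoxyphenyl)(methoxy)methyl]oxolan-2-one | C1C(=O)OC[C@@H]1[C@@H](OC)c1cc(OC)c(OCc2ccccc2)c(OC)c1
F3 | step 4 | (4R)-4-[(R)-(4-benzyloxy-3,5-dimethoxyphenyl)(methoxy)methyl]-3-(trifluoroacetyl)oxolan-2-one | O=C(C1C(=O)OC[C@@H]1[C@@H](OC)c1cc(OC)c(OCc2ccccc2)c(OC)c1)C(F)(F)F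
F4 | step 4 | (4R)-4-[(R)-(4-benzyloxy-3,5-dimethoxyphenyl)(methoxy)methyl]-3-diazooxolan-2-one | [N-]=[N+]=C1C(=O)OC[C@@H]1[C@@H](OC)c1cc(OC)c(OCc2ccccc2)c(OC)c1
F5 | step 10 | (2R,3R)-2-{2,6-dimethoxy-4-[(1R,5R,6R)-2-oxo-3,7-dioxabicyclo[3.3.0]oct-6-yl]phenoxy}-3-hydroxy-3-(4-hydroxy-3-methoxyphenyl)propanoic acid | COc1cc([C@@H](O)[C@H](C(=O)O)Oc2c(OC)cc([C@@H]3OC[C@@H]4C(=O)OC[C@@H]43)cc2OC)ccc1O
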